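The adjacent C3 2-phenylethyl group and C4 oxygen of the benzene ring are disconnected together through a C3–C4 aryne. Because this aryne lies next to the C5 methoxy group (a 3-alkoxyaryne), it is polarised: a carbon nucleophile enters at C3 and the resulting carbanion rests at C4. One pot therefore forms the C3–CH2 bond with 2-phenylethylmagnesium bromide and converts the C4 arylmagnesium into a phenol through borylation and peroxide oxidation. The precursor is 1,3-dimethoxybenzene carrying the 3-hydroxy-3-methylbutyl chain between the methoxy groups (C6) and a bromine at C4, its tertiary alcohol travelling unprotected as the alkoxide. O-Methylation then finishes the target.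

Key step: step 5

Remark: ring carbons are counted from the methoxy-bearing carbon beside the only ring hydrogen (C1 OMe, C2 H, C3 CH2CH2Ph, C4 OMe, C5 OMe, C6 CH2CH2C(CH3)2OH); the target is achiral, so no stereocontrol is needed.

Step 1
Reactants: 1 1,3-dimethoxybenzene; 2 1-bromo-3-methylbut-2-ene
Product: 4 1,3-dimethoxy-2-(3-methylbut-2-en-1-yl)benzene, via 2,6-dimethoxyphenyllithium 3 (not isolated)
Conditions: n-BuLi, THF, 0 °C → rt; then 2, −78 °C → rt
Reagents that add atoms: none
Why: Directed ortho-lithiation removes the hydrogen flanked by both methoxy groups (C6), and SN2 allylation of aryllithium 3 at the primary carbon of the allylic bromide should give the linear prenyl arene.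

Step 2
Reactants: 4 1,3-dimethoxy-2-(3-methylbut-2-en-1-yl)benzene
Product: 5 4-(2,6-dimethoxyphenyl)-2-methylbutan-2-ol
Conditions: Co(acac)2 (20 mol %), PhSiH3, O2 (1 atm), THF, rt
Reagents that add atoms: dioxygen, O=O
Why: In a Mukaiyama hydration, hydrogen-atom transfer from a cobalt hydride to the trisubstituted alkene gives the tertiary radical, which captures O2, and the silane reduces the peroxide, so the Markovnikov tertiary alcohol should form with the arene untouched.

Step 3
Reactants: 5 4-(2,6-dimethoxyphenyl)-2-methylbutan-2-ol
Product: 6 4-(3-bromo-2,6-dimethoxyphenyl)-2-methylbutan-2-ol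
Conditions: NBS (1.0 equiv), MeCN, 0 °C → rt, dark
Reagents that add atoms: N-bromosuccinimide, O=C1CCC(=O)N1Br
Why: Electrophilic aromatic bromination should go to one of the two equivalent positions ortho to one methoxy group and para to the other (C4), since C3 is meta to both and the first bromine deactivates the ring towards a second substitution.

Step 4
Reactants: 7 (2-bromoethyl)benzene
Product: 8 2-phenylethylmagnesium bromide
Conditions: Mg turnings, I2 (cat.), THF, rt → 40 °C, slow addition; used as a titrated solution
Reagents that add atoms: magnesium, [Mg]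
Why: Grignard formation by insertion of magnesium into the primary C–Br bond is routine, and slow addition of the bromide keeps Wurtz coupling low.

Step 5
Reactants: 6 4-(3-bromo-2,6-dimethoxyphenyl)-2-methylbutan-2-ol; 8 2-phenylethylmagnesium bromide
Product: 13 3-(3-hydroxy-3-methylbutyl)-2,4-dimethoxy-6-(2-phenylethyl)phenol, via magnesium alkoxide 9 (not isolated), via aryne 10 (not isolated), via arylmagnesium bromide 11 (not isolated), via dimethyl arylboronate 12 (not isolated)
Conditions: 8 (4 equiv), THF, 0 °C; LiTMP (2 equiv, from TMPH and n-BuLi), −78 °C → rt; B(OMe)3, −78 °C → rt; aq. NaOH, 30% H2O2, 0 °C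
Reagents that add atoms: hydrogen peroxide, OO
Why: The first equivalent of 8 turns the tertiary alcohol into alkoxide 9, after which LiTMP removes the C3 hydrogen, the only one ortho to bromine, and loss of bromide from C4 gives aryne 10, the sole aryne possible because C5 bears no hydrogen. Inductive withdrawal by the C5 methoxy oxygen bends the aryne unsymmetrically and makes C3 the more linear, more electrophilic terminus, so the alkyl carbon of 8 should bond to C3 (flanked only by C2–H) and the carbon–magnesium bond should form at C4, stabilised by the neighbouring oxygen inductively and by coordination, giving 11. Trimethyl borate captures 11 as boronate 12, and hydroperoxide adds to boron and triggers a 1,2-shift of the aryl group from boron to oxygen, which places the new C–O bond exactly at C4. The closest known reaction types are aryne carbomagnesiation with electrophilic trapping of the arylmagnesium, including distal attack on 3-methoxyarynes, and the Grignard–borate–peroxide phenol synthesis. No ring closes and no stereocentre forms. The selectivity required is addition at C3 rather than C4, secured by the sigma-withdrawing C5 methoxy group and reinforced by sterics, the C1 methoxy group para to C4 exerting only a weak remote bias.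

Step 6
Reactants: 13 3-(3-hydroxy-3-methylbutyl)-2,4-dimethoxy-6-(2-phenylethyl)phenol
Product: 14 2-methyl-4-[2,3,6-trimethoxy-4-(2-phenylethyl)phenyl]butan-2-ol
Conditions: MeI, K2CO3, acetone, reflux
Reagents that add atoms: iodomethane, CI
Why: In this Williamson ether synthesis the carbonate ionises only the phenol and not the far less acidic tertiary alcohol, so SN2 methylation should occur at the C4 oxygen alone.

Compound list
1 | 1,3-dimethoxybenzene | COc1cccc(OC)c1 | starting material
2 | 1-bromo-3-methylbut-2-ene | CC(C)=CCBr | starting material
3 | 2,6-dimethoxyphenyllithium | COc1cccc(OC)c1[Li] | intermediate (not isolated)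
4 | 1,3-dimethoxy-2-(3-methylbut-2-en-1-yl)benzene | COc1cccc(OC)c1CC=C(C)C | intermediate
5 | 4-(2,6-dimethoxyphenyl)-2-methylbutan-2-ol | COc1cccc(OC)c1CCC(C)(C)O | intermediate
6 | 4-(3-bromo-2,6-dimethoxyphenyl)-2-methylbutan-2-ol | COc1ccc(Br)c(OC)c1CCC(C)(C)O | intermediate
7 | (2-bromoethyl)benzene | BrCCc1ccccc1 | starting material
8 | 2-phenylethylmagnesium bromide | Br[Mg]CCc1ccccc1 | intermediate
9 | bromomagnesium 4-(3-bromo-2,6-dimethoxyphenyl)-2-methylbutan-2-olate | COc1ccc(Br)c(OC)c1CCC(C)(C)O[Mg]Br | intermediate (not isolated)
10 | bromomagnesium 4-(3,4-didehydro-2,6-dimethoxyphenyl)-2-methylbutan-2-olate (C3–C4 aryne) | COC1=CC#CC(OC)=C1CCC(C)(C)O[Mg]Br | intermediate (not isolated)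
11 | bromomagnesium 4-[3-(bromomagnesio)-2,6-dimethoxy-4-(2-phenylethyl)phenyl]-2-methylbutan-2-olate | COc1cc(CCc2ccccc2)c([Mg]Br)c(OC)c1CCC(C)(C)O[Mg]Br | intermediate (not isolated)
12 | bromomagnesium 4-[3-(dimethoxyboranyl)-2,6-dimethoxy-4-(2-phenylethyl)phenyl]-2-methylbutan-2-olate | COc1cc(CCc2ccccc2)c(B(OC)OC)c(OC)c1CCC(C)(C)O[Mg]Br | intermediate (not isolated)
13 | 3-(3-hydroxy-3-methylbutyl)-2,4-dimethoxy-6-(2-phenylethyl)phenol | COc1cc(CCc2ccccc2)c(O)c(OC)c1CCC(C)(C)O | intermediate
14 | 2-methyl-4-[2,3,6-trimethoxy-4-(2-phenylethyl)phenyl]butan-2-ol | COc1cc(CCc2ccccc2)c(OC)c(OC)c1CCC(C)(C)O | target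

Total step count: 6. Longest linear sequence: 5 steps (steps 1, 2, 3, 5 and 6); step 4 is a one-step side branch that feeds step 5.

Steps most likely to fail

Step 5. Three processes could spoil it:
- The amide base may be captured by the Grignard reagent before it deprotonates C3, so that aryne formation stalls.
- A beta-hydrogen of the Grignard reagent may be transferred to the aryne, or the arylmagnesium may add to a second aryne, instead of clean carbomagnesiation.
- Borylation of the doubly flanked C4 arylmagnesium may be incomplete, leaving protonation at C4 on work-up.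

The fallback avoids the aryne altogether and builds the same two bonds one at a time with known reactions. Setting out from bromide 6, palladium-catalysed hydroxylation (Pd2(dba)3, t-BuXPhos, KOH, 1,4-dioxane/H2O, 100 °C) would give 3-(3-hydroxy-3-methylbutyl)-2,4-dimethoxyphenol F1. Magnesium-mediated ortho-formylation (MgCl2, Et3N, paraformaldehyde, MeCN, reflux) can only occur at C3, the single free position ortho to the phenol, and would give 2-hydroxy-4-(3-hydroxy-3-methylbutyl)-3,5-dimethoxybenzaldehyde F2. Wittig olefination with benzyltriphenylphosphonium chloride and excess KOtBu in THF would give 3-(3-hydroxy-3-methylbutyl)-2,4-dimethoxy-6-(2-phenylethenyl)phenol F3 as an E/Z mixture. Hydrogenation of either isomer (H2, Pd/C, EtOAc) would deliver 13, where the route is rejoined before step 6.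

Step 2. The radical hydration may over-reduce the tertiary radical to the alkane or stop at the peroxide stage. The fallback replaces hydration by oxidation and hydride delivery. From alkene 4, epoxidation (mCPBA, NaHCO3, CH2Cl2, 0 °C) would give racemic 2-[(2,6-dimethoxyphenyl)methyl]-3,3-dimethyloxirane F4. LiAlH4 in THF should then deliver hydride to the less substituted epoxide carbon and return the tertiary alcohol 5.

Step 1. Allylic transposition during the alkylation (attack at the tertiary end of the allyl system) or incomplete lithiation would contaminate or diminish 4. The fallback builds the side chain by cross-coupling. From 1, lithiation to 3 as in step 1 and quenching with I2 would give 2-iodo-1,3-dimethoxybenzene F5. Sonogashira coupling with 2-methylbut-3-yn-2-ol (PdCl2(PPh3)2, CuI, Et3N, 60 °C) would give 4-(2,6-dimethoxyphenyl)-2-methylbut-3-yn-2-ol F6. Full hydrogenation (H2, Pd/C, EtOH) would give 5, rejoining the route there and bypassing both 4 and step 2.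

Further compounds
F1 | step 5 | 3-(3-hydroxy-3-methylbutyl)-2,4-dimethoxyphenol | COc1ccc(O)c(OC)c1CCC(C)(C)O
F2 | step 5 | 2-hydroxy-4-(3-hydroxy-3-methylbutyl)-3,5-dimethoxybenzaldehyde | COc1cc(C=O)c(O)c(OC)c1CCC(C)(C)O
F3 | step 5 | 3-(3-hydroxy-3-methylbutyl)-2,4-dimethoxy-6-(2-phenylethenyl)phenol (E/Z mixture) | COc1cc(C=Cc2ccccc2)c(O)c(OC)c1CCC(C)(C)O
F4 | step 2 | 2-[(2,6-dimethoxyphenyl)methyl]-3,3-dimethyloxirane (racemic) | COc1cccc(OC)c1CC1OC1(C)C
F5 | step 1 | 2-iodo-1,3-dimethoxybenzene | COc1cccc(OC)c1I
F6 | step 1 | 4-(2,6-dimethoxyphenyl)-2-methylbut-3-yn-2-ol | COc1cccc(OC)c1C#CC(C)(C)O
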